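**Assumption (one line):** The target SMILES has no stereocentres, so the molecule is achiral and no stereocontrol is needed. Acylation of the 5‑alkylresorcinol pattern is assumed to occur between the alkyl and oxygen substituents.

## Retrosynthesis
1. Siphulin comes from global demethylation (aryl OMe and CO2Me) of the permethylated chromone **12**.
2. **12** comes from acid cyclodehydration of the 1,3‑diketone **11**. This is the only ring formed in the route, the γ‑pyranone; both benzene rings are already present in the starting materials.
3. **11** comes from Claisen condensation of the o‑hydroxyacetophenone **5** with the homophthalate diester **10**.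
4. **5** comes from 1‑bromo‑3,5‑dimethoxybenzene by Kumada heptylation, then AlCl3 acylation with ortho‑demethylation.
5. **10** comes from orsellinic acid by permethylation, then lateral lithiation and C‑acylation.

## Route

**Step 1**
Reactants: 1 (1‑bromo‑3,5‑dimethoxybenzene); 2 (heptylmagnesium bromide)
Product: 3 (1‑heptyl‑3,5‑dimethoxybenzene)
Conditions: NiCl2(dppp) (2 mol %), THF/Et2O, 0 °C → rt, 12 h
Reagents that add atoms: 2, CCCCCCC[Mg]Br (it supplies the heptyl group)
Why: Ni‑catalysed Kumada cross‑coupling joins the aryl bromide and the primary alkyl Grignard. No stereocentre is formed.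

**Step 2**
Reactants: 3; 4 (acetyl chloride)
Product: 5 (1‑(6‑heptyl‑2‑hydroxy‑4‑methoxyphenyl)ethan‑1‑one)
Conditions: AlCl3 (3 equiv), CH2Cl2, 0 °C → rt, 4 h; aqueous HCl quench
Reagents that add atoms: 4, CC(=O)Cl (it supplies the acetyl group)
Why: Friedel–Crafts acylation goes at the ring carbon that is ortho to one OMe, para to the other and ortho to heptyl, and avoids the carbon flanked by two OMe groups. Excess AlCl3 then chelates the new C=O and cleaves only the adjacent OMe, leaving the chelated o‑hydroxyacetophenone. No stereocentre is formed.

**Step 3**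
Reactants: 6 (orsellinic acid, 2,4‑dihydroxy‑6‑methylbenzoic acid); 7 (iodomethane)
Product: 8 (methyl 2,4‑dimethoxy‑6‑methylbenzoate)
Conditions: MeI (4 equiv), K2CO3 (4 equiv), DMF, rt, 16 h
Reagents that add atoms: 7, CI (it supplies the methyl groups on both phenols and the carboxylate)
Why: Williamson O‑alkylation and carboxylate alkylation give the fully methylated, lithiation‑ready toluate. No stereocentre is formed.

**Step 4**
Reactants: 8 (2.0 equiv); 9 (methyl chloroformate, 1.0 equiv, limiting)
Product: 10 (methyl 2‑[2‑(methoxycarbonyl)‑3,5‑dimethoxyphenyl]acetate)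
Conditions: LDA (2.1 equiv), THF, −78 °C, 1 h; then ClCO2Me, −78 °C → 0 °C; aqueous NH4Cl; unreacted 8 recovered
Reagents that add atoms: 9, COC(=O)Cl (it supplies the CO2Me group)
Why: Lateral lithiation of the hindered o‑toluate ester gives the benzylic anion, which is C‑acylated by the chloroformate. The second equivalent of anion deprotonates the more acidic product, which prevents over‑acylation. No stereocentre is formed.

**Step 5**
Reactants: 5 (1.0 equiv); 10 (1.5 equiv)
Product: 11 (1‑(6‑heptyl‑2‑hydroxy‑4‑methoxyphenyl)‑4‑[2‑(methoxycarbonyl)‑3,5‑dimethoxyphenyl]butane‑1,3‑dione)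
Conditions: NaH (5 equiv), THF, 0 °C → 65 °C, 12 h; aqueous NH4Cl to pH 5
Reagents that add atoms: none
Why: Claisen condensation of the phenoxide/enolate of 5 with the unhindered CH2CO2Me ester of 10. The 2,6‑disubstituted aryl ester is too hindered to react. Irreversible deprotonation of the product diketone drives the reaction. No stereocentre is formed.

**Step 6**
Reactants: 11
Product: 12 (methyl 2‑[(5‑heptyl‑7‑methoxy‑4‑oxo‑4H‑chromen‑2‑yl)methyl]‑4,6‑dimethoxybenzoate)
Conditions: TsOH·H2O (0.3 equiv), toluene, 110 °C, Dean–Stark, 3 h
Reagents that add atoms: none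
Why: Acid‑catalysed cyclodehydration, in which the free ortho phenol condenses onto the distal ketone (Baker–Venkataraman‑type chromone closure) and loses H2O to give the 2‑substituted chromone. No stereocentre is formed.

**Step 7**
Reactants: 12
Product: 13 (siphulin)
Conditions: BBr3 (8 equiv), CH2Cl2, −78 °C → rt, 16 h; quench with cold H2O at 0 °C
Reagents that add atoms: none
Why: BBr3 cleaves all three aryl methyl ethers and the hindered methyl ester, giving the free acid after aqueous work‑up. The chromone, heptyl chain and 1,3‑oxygenation pattern are unaffected, and the molecule has no stereocentres to scramble.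

## Checks
- **Structure match:** 13 is 5‑heptyl‑7‑hydroxychromone with a 2‑CH2 link to a 2‑carboxy‑3,5‑dihydroxyphenyl ring. This matches the target SMILES, with formula C24H26O7.
- **Atom balance:** 5 (C16H24O3) + 10 (C13H16O6) − MeOH gives 11 (C28H36O8). Loss of H2O gives 12 (C28H34O7). Loss of four CH2 in the demethylation gives C24H26O7.
- **Functional group survival:**
  - The free phenol in 5 is compatible with NaH, since it is needed as the phenoxide.
  - The methyl ethers and esters survive Steps 1–6.
  - BBr3 is used only in the last step.
- **Stereochemistry:** There are none, so nothing can be scrambled.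

## Compound list
1 | 1‑bromo‑3,5‑dimethoxybenzene | COc1cc(Br)cc(OC)c1 | starting material
2 | heptylmagnesium bromide | CCCCCCC[Mg]Br | starting material
3 | 1‑heptyl‑3,5‑dimethoxybenzene | CCCCCCCc1cc(OC)cc(OC)c1 | intermediate
4 | acetyl chloride | CC(=O)Cl | starting material
5 | 1‑(6‑heptyl‑2‑hydroxy‑4‑methoxyphenyl)ethanone | CCCCCCCc1cc(OC)cc(O)c1C(C)=O | intermediate
6 | orsellinic acid | Cc1cc(O)cc(O)c1C(=O)O | starting material
7 | iodomethane | CI | starting material
8 | methyl 2,4‑dimethoxy‑6‑methylbenzoate | COC(=O)c1c(C)cc(OC)cc1OC | intermediate
9 | methyl chloroformate | COC(=O)Cl | starting material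
10 | methyl 2‑[2‑(methoxycarbonyl)‑3,5‑dimethoxyphenyl]acetate | COC(=O)Cc1cc(OC)cc(OC)c1C(=O)OC | intermediate
11 | 1,3‑diketone (Claisen product) | CCCCCCCc1cc(OC)cc(O)c1C(=O)CC(=O)Cc1cc(OC)cc(OC)c1C(=O)OC | intermediate
12 | methyl 2‑[(5‑heptyl‑7‑methoxy‑4‑oxochromen‑2‑yl)methyl]‑4,6‑dimethoxybenzoate | CCCCCCCc1cc(OC)cc2oc(Cc3cc(OC)cc(OC)c3C(=O)OC)cc(=O)c12 | intermediate
13 | siphulin (achiral) | CCCCCCCc1cc(O)cc2oc(Cc3cc(O)cc(O)c3C(=O)O)cc(=O)c12 | target

**Total steps:** 7 (Steps 3 and 4 form a parallel branch feeding Step 5).
**Longest linear sequence:** 5 steps (Steps 1, 2, 5, 6, 7).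

## Three steps most likely to fail
1. **Step 5 (Claisen).** The acidic benzylic CH2 of 10 may quench the enolate or form a ketene. The diketonate may also undergo Dieckmann cyclisation onto the ortho ester to give a naphthol.
   - Fallback: change the acyl donor to commercial methyl 3,5‑dimethoxyphenylacetate in the same Claisen and cyclisation. Then install the carboxyl ortho to CH2 on the finished chromone by Vilsmeier formylation (this ring position is the most reactive) and Pinnick oxidation, and finish with BBr3.
2. **Step 7 (global BBr3 deprotection).** The product is a 2,4‑dihydroxybenzoic acid, which is prone to decarboxylation, and the hindered ester may cleave incompletely.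
   - Fallback: change the protecting groups to benzyl ethers on the phenols and a tert‑butyl ester on the acid, using tert‑butyl 2,4‑bis(benzyloxy)‑6‑methylbenzoate for the lateral‑lithiation fragment. Deprotect by H2/Pd‑C, then TFA, with no strong Lewis acid.
3. **Step 2 (AlCl3 acylation/demethylation).** Regioselectivity or over‑demethylation could give mixtures.
   - Fallback: demethylate 3 with BBr3 to 5‑heptylresorcinol and acylate by Houben–Hoesch (MeCN, ZnCl2, HCl). Then selectively methylate the unchelated 4‑OH (MeI, K2CO3, acetone) to give 5.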